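I decided to judge these flasks by one number, the reagent exposure, which is mean [reagent] times time, and to read the fall of substrate as pseudo-first-order over that mean.

common to all: substrate 0.18 M
- west: reagent 0.22 M; run made earlier
- north-west: reagent 1.4 M; run made earlier
- eta: reagent 0.190 M; time 6.0 h
- epsilon: reagent 0.470 M; time 6.0 h
- beta: reagent 1.20 M; time 6.0 h

| run | time / h | single product / % | double product / % | substrate / % | tris adduct / % |
|---|---|---|---|---|---|
| west | 0.333 | 2 | 0 | 93 | 0 |
| west | 0.667 | 8 | 3 | 89 | 0 |
| west | 1.33 | 8 | 0 | 82 | 0 |
| west | 2.00 | 19 | 3 | 81 | 0 |
| west | 4.00 | 24 | 0 | 66 | 0 |
| north-west | 0.417 | 19 | 0 | 80 | 0 |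
| north-west | 1.00 | 39 | 4 | 53 | 4 |
| north-west | 2.00 | 54 | 13 | 32 | 0 |
| north-west | 3.00 | 56 | 26 | 20 | 3 |
| north-west | 4.00 | 51 | 33 | 11 | 4 |

(standard deviation of a reading: 2 percentage points)

- what was read earlier has a scatter of 2 percentage points, one standard deviation

- which of these there is most of at the end, counted by the substrate in it, eta (substrate / tris adduct / single product / double product)
- which of these there is most of at the end, counted by the substrate in it, epsilon (substrate / tris adduct / single product / double product)
- which of these there is most of at the end, counted by the substrate in it, beta (substrate / tris adduct / single product / double product)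
- amount of the one of these that there is most of at the end, in percent of the substrate charged, eta
- amount of the one of these that there is most of at the end, in percent of the substrate charged, epsilon
- amount of the one of these that there is most of at the end, in percent of the substrate charged, beta

Turn the question round: what must be true for substrate to lose first place in eta? Substrate holding more than half of its charge leads whatever the rest is, so it must fall below that. The west run gave me the constant. Its last reading showed 66% of its substrate at 4.00 h, and I put that loss back into the reagent, one reagent per substrate, so I took its mean [reagent] as 0.189 M. That gave a reading of k = 0.00914 M⁻¹ min⁻¹, with the scatter of its readings. So 75.8 M·min is the crossover exposure, the exposure that brings substrate down to half its charge, the natural log of two over k.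

At charged [reagent], eta has 68.4 M·min, already less than that. Going round once more with the first answer's loss put back, its exposure falls to 53.3 M·min, a fraction 0.703 of the crossover, and substrate comes to 61.4%. So I committed to substrate for eta. The same round puts epsilon at 144 M·min and beta at 400 M·min, both more than the crossover, so I expected substrate below half in those two flasks.

The forecast named substrate at 61% for eta, single product at 54% for epsilon and single product at 47% for beta, on the grounds “The runs fit consecutive steps, substrate → single → double”.

The flasks gave substrate at 59.6% in eta, single product at 50.1% in epsilon and single product at 47.3% in beta.

    2 substrate → homo dimer (k = 0.00110 M⁻¹ min⁻¹)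
    reagent + single product → double product (k = 0.00260 M⁻¹ min⁻¹)
    substrate + reagent → single product (k = 0.00730 M⁻¹ min⁻¹)
    reagent + double product → tris adduct (k = 2.80 × 10⁻⁴ M⁻¹ min⁻¹)
    reagent + tris adduct → tetra adduct (k = 5.80 × 10⁻⁴ M⁻¹ min⁻¹)

With 68% of its reagent left at the end, and taking the mean of charge and end, I reckoned the exposure of eta at 57.3 M·min, less than 75.8 M·min. In eta, the half-life of substrate by the making of single product alone, at charged concentrations, was 8.3 h, longer than the 6.0 h allowed. For eta left until 15 h, one round gave me an exposure of 107 M·min, more than 75.8 M·min, and a reckoned substrate of 37.6%. That flask holds 35.9% substrate and 43.1% single product, so single product leads there.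

The earlier runs and the new flask were generated by integration for an exercise, and the scatter is random.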